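**Plan**
- Retrosynthesis cuts, in order: the O1–C2 bond of ring C (retro-oxa-Michael) to the acyclic chalcone 8; the enone C=C (retro-Claisen–Schmidt) to aldehyde 3 and acetophenone 5; the geranyl–O bond (retro-Williamson).
- Forward: geranyl ether first, ring A masked as a bis-THP ether, the three-carbon chain joined by aldol condensation, acetals removed, ring C closed last. Rings A and B are bought.
- Enabling feature: in 8 a phenol oxygen of the phloroglucinol ring A, ortho to the ketone, sits at six-ring distance from the electrophilic β-carbon (the future C2) of the aryl enone. This 2',4',6'-trihydroxychalcone is the native substrate type of chalcone isomerase.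
- Stereochemistry: the single stereocentre C2 (S) is set in the ring closure by the enzyme (catalyst control). The 2E alkene is carried in from geranyl bromide.

Key step: step 5

Remark: the target descriptor corresponds to (2S), the sense of closure given by chalcone isomerase; the recombinant enzyme is treated as an accessible biocatalyst, and the THP acetal carbons of 5, 6 and 7 are stereorandom (diastereomer mixtures, without consequence).

**Step 1**
Reactants: 1 4-hydroxybenzaldehyde; 2 geranyl bromide ((2E)-1-bromo-3,7-dimethylocta-2,6-diene)
Product: 3 4-{[(2E)-3,7-dimethylocta-2,6-dien-1-yl]oxy}benzaldehyde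
Conditions: K2CO3 (1.5 equiv), DMF, rt
Reagents that add atoms: none
Why: Williamson ether synthesis, in which the phenoxide displaces bromide at the primary allylic carbon by SN2, so the 2E geometry is carried over unchanged and no stereocentre is formed.

**Step 2**
Reactants: 4 2',4',6'-trihydroxyacetophenone (dried)
Product: 5 1-[2-hydroxy-4,6-bis(tetrahydro-2H-pyran-2-yloxy)phenyl]ethanone
Conditions: 3,4-dihydro-2H-pyran (2.5 equiv), PPTS (cat.), CH2Cl2–dioxane, 0 °C to rt
Reagents that add atoms: 3,4-dihydro-2H-pyran, C1=COCCC1
Why: Acid-catalysed tetrahydropyranylation (addition of phenol OH to the enol ether via the oxocarbenium ion) should take the para OH and one ortho OH, while the other ortho OH, held in a strong hydrogen bond to the acetyl C=O, is expected to stay free.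

**Step 3**
Reactants: 5 1-[2-hydroxy-4,6-bis(tetrahydro-2H-pyran-2-yloxy)phenyl]ethanone; 3 4-(geranyloxy)benzaldehyde
Product: 7 (2E)-3-[4-(geranyloxy)phenyl]-1-[2-hydroxy-4,6-bis(tetrahydro-2H-pyran-2-yloxy)phenyl]prop-2-en-1-one, via aldol adduct 6 (not isolated)
Conditions: KOH (50% aq.), EtOH, 0 °C to rt, dark; aq. NH4Cl work-up
Reagents that add atoms: none
Why: Claisen–Schmidt condensation, in which the ketone enolate adds to the non-enolisable aldehyde and E1cB loss of hydroxide from 6 gives the thermodynamically preferred E enone, the THP acetals, the allylic ether and the alkenes being inert to hydroxide.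

**Step 4**
Reactants: 7 bis-THP chalcone
Product: 8 (2E)-3-[4-(geranyloxy)phenyl]-1-(2,4,6-trihydroxyphenyl)prop-2-en-1-one
Conditions: PPTS (0.2 equiv), MeOH–THF, 40 °C, dark; NaH2PO4 buffer (pH 5) work-up, cold; used at once
Reagents that add atoms: none
Why: Acid-catalysed transacetalisation transfers both tetrahydropyranyl groups to methanol under a pyridinium acid that is expected to be too weak to ionise the geranyl aryl ether or to drive acid-mediated ring closure, so the acyclic E chalcone should result.

**Step 5**
Reactants: 8 (2E)-3-[4-(geranyloxy)phenyl]-1-(2,4,6-trihydroxyphenyl)prop-2-en-1-one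
Product: 10 (2S)-2-[4-(geranyloxy)phenyl]-5,7-dihydroxy-2,3-dihydro-4H-chromen-4-one, via enzyme-bound enol 9 (not isolated)
Conditions: chalcone isomerase (EC 5.5.1.6, recombinant type 1 enzyme, e.g. from Medicago sativa), KH2PO4/K2HPO4 buffer (50 mM, pH 6.5), DMSO (10% v/v), 2-hydroxypropyl-β-cyclodextrin, 25 °C, dark, Ar, 8 dosed slowly; then citric acid to pH 4, EtOAc
Reagents that add atoms: none
Why: Chalcone isomerase binds the chalcone with one of the two equivalent ortho hydroxyls of ring A ionised (this OH is unusually acidic, being ortho to the ketone on a phloroglucinol ring), and the phenoxide adds in conjugate fashion to the enone β-carbon to give the enzyme-bound enolate 9, which is protonated at the α-carbon to release the ketone. The closest known reaction type is the native reaction of this enzyme class, the intramolecular oxa-Michael addition that converts 2',4',6'-trihydroxychalcones such as naringenin chalcone into (2S)-flavanones; the substrate here differs only by the ether at the para position of ring B, which is expected to point toward the solvent-exposed mouth of the binding cleft. Ring C, the dihydropyran-4-one, closes in the 6-endo-trig mode by formation of the O1–C2 bond. The new stereocentre C2 is set as S by the chiral active site (catalyst control), which holds the enone in one conformation and lets the phenoxide reach only one face of the β-carbon; the substrate has no stereocentre of its own. The step needs enantioface selectivity and an enzymatic rate well above that of the spontaneous, racemic closure: the intact 2',4',6'-trihydroxy pattern of ring A secures recognition, the symmetry of ring A makes both ortho hydroxyls lead to the same product, and pH 6.5 with slow substrate dosing keeps the free phenoxide and hence the background reaction low. The acidic quench and a base-free work-up should keep the 5-hydroxyflavanone from racemising by reversible ring opening.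

**Compound list**
1 | 4-hydroxybenzaldehyde | O=Cc1ccc(O)cc1 | starting material
2 | geranyl bromide, (2E)-1-bromo-3,7-dimethylocta-2,6-diene | CC(C)=CCC/C(C)=C/CBr | starting material
3 | 4-{[(2E)-3,7-dimethylocta-2,6-dien-1-yl]oxy}benzaldehyde | CC(C)=CCC/C(C)=C/COc1ccc(C=O)cc1 | intermediate
4 | 2',4',6'-trihydroxyacetophenone | CC(=O)c1c(O)cc(O)cc1O | starting material
5 | 1-[2-hydroxy-4,6-bis(tetrahydro-2H-pyran-2-yloxy)phenyl]ethanone (diastereomer mixture at the acetal carbons) | CC(=O)c1c(O)cc(OC2CCCCO2)cc1OC3CCCCO3 | intermediate
6 | aldol adduct, 3-[4-(geranyloxy)phenyl]-3-hydroxy-1-[2-hydroxy-4,6-bis(tetrahydro-2H-pyran-2-yloxy)phenyl]propan-1-one (stereorandom) | CC(C)=CCC/C(C)=C/COc1ccc(C(O)CC(=O)c2c(O)cc(OC3CCCCO3)cc2OC4CCCCO4)cc1 | intermediate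
7 | (2E)-3-[4-(geranyloxy)phenyl]-1-[2-hydroxy-4,6-bis(tetrahydro-2H-pyran-2-yloxy)phenyl]prop-2-en-1-one | CC(C)=CCC/C(C)=C/COc1ccc(/C=C/C(=O)c2c(O)cc(OC3CCCCO3)cc2OC4CCCCO4)cc1 | intermediate
8 | (2E)-3-[4-(geranyloxy)phenyl]-1-(2,4,6-trihydroxyphenyl)prop-2-en-1-one | CC(C)=CCC/C(C)=C/COc1ccc(/C=C/C(=O)c2c(O)cc(O)cc2O)cc1 | intermediate
9 | enzyme-bound enol(ate), drawn as the neutral enol (2S)-2-[4-(geranyloxy)phenyl]-2H-chromene-4,5,7-triol | CC(C)=CCC/C(C)=C/COc1ccc([C@@H]2C=C(O)c3c(O)cc(O)cc3O2)cc1 | intermediate
10 | (2S)-2-[4-(geranyloxy)phenyl]-5,7-dihydroxy-2,3-dihydro-4H-chromen-4-one | CC(C)=CCC/C(C)=C/COc1ccc([C@@H]2CC(=O)c3c(O)cc(O)cc3O2)cc1 | target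

**Count**
Total steps: 5. Longest linear sequence: 4 steps (4 → 5 → 7 → 8 → 10, or 1 → 3 → 7 → 8 → 10).

**Steps most likely to fail**

Step 5. The enzyme may bind the lipophilic, geranyl-extended substrate poorly, or the substrate may aggregate in buffer. Spontaneous, non-selective closure would then compete and the enantiomeric purity would erode. The fallback sets out from 8 and comes back at 10, replacing catalyst-controlled induction by resolution with recycling. Heating 8 with NaOAc in EtOH at reflux should close it to racemic 2-[4-(geranyloxy)phenyl]-5,7-dihydroxychroman-4-one F1. Preparative chromatography on a chiral stationary phase (amylose tris(3,5-dimethylphenylcarbamate), hexane/2-propanol) should separate 10 from the (2R)-enantiomer F2. F2 is returned to F1 by renewed warming with NaOAc in EtOH, where reversible ring opening through 8 racemises C2, and is resolved again.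

Step 4. The freed 2',6'-dihydroxychalcone may close prematurely by non-enzymatic oxa-Michael addition during the acid treatment, the work-up or on silica, so that racemate would enter the key step. The fallback sets out from 7 and comes back at 8, replacing kinetic avoidance of the closure by thermodynamic control in strong base. The transacetalisation is run without regard to ring closure. The crude mixture of 8 and racemic flavanone F1 (the same compound as in the fallback to step 5) is dissolved in concentrated aqueous-ethanolic KOH under argon. There retro-oxa-Michael (E1cB) opening makes the chalcone polyphenoxide the stable form. The solution is run into ice-cold dilute HCl (to pH 4), and the precipitated 8 is collected and used at once. This fallback makes no compound beyond those already named.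

Step 2. The tetrahydropyranylation may stop short or overrun, and the labile ortho acetal may be lost on silica, giving mixtures of mono-, bis- and tris-ethers that are hard to separate. The fallback sets out from 3 and 4 and comes back at 8, dropping protection altogether and bypassing steps 2 to 4. Ketone 4 and aldehyde 3 are condensed directly in concentrated KOH in EtOH–H2O at rt under argon over an extended time. Reactant and product are then polyphenoxides and the product cannot close. The mixture is quenched into ice-cold dilute HCl (to pH 4) to precipitate 8. A lower conversion is to be expected, because the polyanion of 4 enolises reluctantly; unreacted 3 should be recoverable.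

**Further compounds**
F1 | step 5 | racemic 2-[4-(geranyloxy)phenyl]-5,7-dihydroxychroman-4-one | CC(C)=CCC/C(C)=C/COc1ccc(C2CC(=O)c3c(O)cc(O)cc3O2)cc1
F2 | step 5 | (2R)-2-[4-(geranyloxy)phenyl]-5,7-dihydroxy-2,3-dihydro-4H-chromen-4-one | CC(C)=CCC/C(C)=C/COc1ccc([C@H]2CC(=O)c3c(O)cc(O)cc3O2)cc1
F0 | step 4 | none | none
F0 | step 2 | none | none
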